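The partner in Thursday's flask enters evenly over 2.50 d, and the question is what that ramp costs in product.

| flask | starting material | partner | base | remark | time |
|---|---|---|---|---|---|
| larch | 0.10 M | 1.2 equiv | 0.050 equiv | run made earlier |  |
| maple | 0.10 M | 1.2 equiv | 0.034 equiv | run made earlier |  |
| birch | 0.10 M | 1.2 equiv | 0.075 equiv | run made earlier |  |
| cedar | 0.20 M | 1.2 equiv | 0.050 equiv | run made earlier |  |
| Friday's | 0.10 M (fed, over 2.50 d) | 1.20 equiv | 0.0500 equiv | a stirred flask in which starting material is dosed at a steady rate over 2.50 d without added volume, worked up at 2.5 d | 2.5 d |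
| Saturday's | 0.10 M | 1.20 equiv | 0.0500 equiv | one stirred flow tank at steady state, fed with the mixture as stated, mean residence time 2.5 d |  |
| Monday's | 0.10 M | 1.20 equiv | 0.0500 equiv | a closed flask charged with all of it at once and left for 2.5 d | 2.5 d |
| Thursday's | 0.10 M | 1.20 equiv (fed, over 2.50 d) | 0.0500 equiv | all but partner at the start; partner goes in evenly over 2.50 d, the run ends at 2.5 d | 2.5 d |

larch run (percent of the starting material charged)

| time / d | product / % | starting material / % |
|---|---|---|
| 0.208 | 0.7 | 98.9 |
| 0.333 | 0.7 | 99.7 |
| 0.500 | 1.2 | 98.1 |
| 0.833 | 1.4 | 98.7 |
| 1.67 | 4.2 | 96.9 |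
| 2.50 | 5.3 | 95.1 |

maple run (percent of the starting material charged)

| time / h | product / % | starting material / % |
|---|---|---|
| 4.00 | 0.3 | 100.4 |
| 6.00 | 0.6 | 99.4 |
| 10.0 | 0.8 | 98.0 |
| 20.0 | 2.2 | 98.3 |
| 30.0 | 2.7 | 97.5 |
| 50.0 | 3.9 | 95.6 |

birch run (percent of the starting material charged)

| time / h | product / % | starting material / % |
|---|---|---|
| 3.00 | 0 | 99.2 |
| 10.0 | 1.0 | 98.9 |
| 15.0 | 0.8 | 98.7 |
| 25.0 | 1.9 | 97.4 |
| 40.0 | 4.6 | 96.3 |
| 50.0 | 4.4 | 95.7 |

cedar run (percent of the starting material charged)

| time / h | product / % | starting material / % |
|---|---|---|
| 4.00 | 0.9 | 98.5 |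
| 12.0 | 2.5 | 97.6 |
| 20.0 | 3.2 | 96.3 |
| 30.0 | 5.1 | 94.3 |
| 50.0 | 21.4 | 78.2 |

(readings scatter by 0.5 percentage points)

- the stated concentrations are those of everything mixed, before any reaction; amounts are the same in each set-up
- the numbers in the tables scatter by 0.5 percentage points (one standard deviation)
- the feed brings no volume worth counting
- the earlier runs were made in a closed, stirred flask
- a reading or a percentage of product counts all its forms, free or not

- the set-up with the highest amount of product at the outlet or at the end, in percent of the starting material put in ("none" if the first two lie within 2 percentage points) (Friday's / Saturday's / Monday's / Thursday's / none)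
- amount of product at the outlet or at the end, in percent of the starting material put in, Friday's
- amount of product at the outlet or at the end, in percent of the starting material put in, Saturday's
- amount of product at the outlet or at the end, in percent of the starting material put in, Monday's
- amount of product at the outlet or at the end, in percent of the starting material put in, Thursday's

At 50.0 h, maple with 0.034 equiv of base reads 3.9% and birch with 0.075 equiv reads 4.4%, a gap of 0.5 percentage points against a scatter of 0.5 points. Cedar, at twice the concentration, makes percent twice as fast as larch, reading 5.1% at 30.0 h. Its induction period ends after product passes the base charge of 0.050 equiv, and it reads 21.4% at 50.0 h.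

Take the rate as proportional to the partner present, which is assumed. Larch, with its whole partner charge in from the start, then bounds Thursday's from above at a reading of 5.3%. Two time steps narrow this to between 1.32% and 3.98%, and four steps to between 1.99% and 3.31%. The bounds close on the mean of the ramp, a share f = 0.5 of full partner, and that mean is exact for a straight line. Depletion adds a further error, and larch still reads 95.1% starting material at its end. With y, c and t the larch product, concentration and time, the background yield Y and the base margin M, which is Y per base charge e, are:

Y = f · y · (flask's c / larch c) · (flask's t / larch t) = 2.65%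

M = Y / e = 0.530

This reckoning is trusted for Thursday's, whose base margin stands below 1, the level near which cedar read 1.02 at 30.0 h, before its rise.

The forecast gives 2.7% for Friday's, 30% for Saturday's, 5.4% for Monday's and 2.7% for Thursday's, inside the four-step bracket, with Saturday's best, and says of the tank's low state “right on the threshold, so the outcome is knife-edge”.

Thursday's gives 2.64%, Friday's 2.64%, Monday's 5.33% and Saturday's 27.6%, so Saturday's is best. Thursday's ends with 48% of its base unbound at M = 0.530. Monday's, with f = 1, has M = 1.06, and its unbound base stands at 6.0% at 2.50 d.

    starting material + partner + by-product → product + 2 by-product (k = 0.0579 L² mol⁻² min⁻¹)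
    partner + product ⇌ idle adduct, settled at all times (K = 28.1 L mol⁻¹)
    base + by-product ⇌ salt, settled at all times (K = 25000 L mol⁻¹)
    starting material + partner → product + by-product (k = 1.26 × 10⁻⁴ L mol⁻¹ min⁻¹)

Thursday's recipe at 0.25 M reckons to Y = 6.62% and M = 1.32, above 1. That flask computes to 8.52%, with 0.45% of its base unbound.

All runs are calculated on assumed constants, and the scatter is random.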